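The amounts are c(D) = 20 mM and c(Z) = 26.0 mM at 110 °C, and the examiner asks what the flask holds at 4.0 min and which move then pays.

| flask | D | Z | temperature | remark | time |
|---|---|---|---|---|---|
| cedar | 20 mM | 26 mM | 110 °C | the very flask that is asked about, followed so far |  |
| alder | 40 mM | 26 mM | 116 °C | run made earlier |  |
| flask | 20 mM | 26.0 mM | 110 °C |  | 4.0 min |

cedar run (percent of the D charged)

| time / min | L / % | D / % |
|---|---|---|
| 0.500 | 26.9 | 53.7 |
| 1.00 | 35.0 | 37.0 |
| 1.50 | 40.8 | 28.6 |
| 2.00 | 41.8 | 25.1 |
| 2.50 | 40.5 | 20.1 |
| 3.00 | 41.7 | 18.8 |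

alder run (percent of the D charged)

| time / s | L / % | D / % |
|---|---|---|
| 10.0 | 15.6 | 73.9 |
| 15.0 | 19.5 | 68.1 |
| 25.0 | 22.5 | 60.3 |
| 40.0 | 26.3 | 54.3 |
| 80.0 | 28.6 | 47.2 |
| 120 | 31.1 | 40.3 |

(readings scatter by 1 percentage point)

- Monday's: at 4.0 min add Z, 50.0 % of the amount charged, then wait 8.0 min
- Wednesday's: change nothing and wait 8.0 min more
- Sunday's: at 4.0 min raise the temperature by 20 K, then wait 8.0 min
- Tuesday's: at 4.0 min add D, 50.0 % of the amount charged, then wait 8.0 min

- the volume of additions can be left aside
- a reading or a percentage of L counts all its forms, free or not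
- a reading of D is of its free form alone

- L, in percent of the D first charged, at 4.0 min
- which option adds most L ("none" when 2 percentage points or less is all one gets) (Monday's / Wednesday's / Sunday's / Tuesday's / none)
- L present, in percent of the D first charged, after Sunday's
- L present, in percent of the D first charged, after Tuesday's

What do the cedar readings, taken on this very flask, tell you? At 3.00 min, cedar shows L at 41.7 % and D at 18.8 %, so its ratio is 0.514. I call this the spent yield, the L standing per unit of D gone from the charge, a rough selectivity.

Is it steady? No, at 0.500 min cedar reads 0.581, which is higher.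

So where is the weak spot? The yield is an average over the run. From 1.50 min to 3.00 min, cedar's D fell 9.8 percentage points while L rose 0.9 points, on readings scattered by 1 point. The same ratio over that stretch reads 0.0918, lower than the spent yield.

What do you commit to? My own reckoning holds L near 41.7 % at 4.0 min. Tuesday's dose of 50.0 %, if spent whole at the late ratio, brings 4.6 points. On paper that figure clears the margin of 2 points, but it rests on a rise of 0.9 points between two readings that each scatter by 1 point, so I don't count it as a gain and answer none.

The forecast parts from me on the move: 42 % now, Tuesday's as best, 43 % after Sunday's and 52 % after Tuesday's, on the ground that “Fresh D is the one real lever”.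

The flask gives 40.7 % at 4.0 min, 6.42 % after Sunday's and 41.3 % after Tuesday's. Tuesday's gain of 0.59 points is the highest of the four, but it stays under 2 points, so the answer is none.

    D + Z ⇌ L (K = 22.0 L mol⁻¹, k = 1.00 L mol⁻¹ s⁻¹, Ea = 52.0 kJ mol⁻¹, ΔH = −37.0 kJ mol⁻¹)
    D + Z ⇌ G (K = 1000 L mol⁻¹, k = 0.440 L mol⁻¹ s⁻¹, Ea = 43.0 kJ mol⁻¹, ΔH = −72.0 kJ mol⁻¹)
    Q ⇌ L, rate k3*(cs3 - [L]) while solid is left; crystals form when [L] > cs3 (solubility = 0.830 mM, k = 0.0850 s⁻¹)
    (constants at 110 °C)

At 4.00 min this flask has spent 83.7 % of its D, so the spent yield of 0.514 reckons 43.0 % of L, its form Q counted in, against the 40.7 % found. The neighbour with c(D) = 34 mM has Z as limiting reagent, at 0.765 equiv. At 4.00 min it keeps 32 % of its D free, so 68.0 % is spent, and the same yield reckons 35.0 % of L. That neighbour holds L at 35.6 %.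

(Readings and results stem from a simulated flask for an exercise; the scatter is artificial.)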